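**Retrosynthetic overview**

- The strategy rests on the cis-fused furo[3,4-c]furan (C1, O2, C3, C3a, C4, O5, C6, C6a): both aryl-bearing carbons, C1 and C4, are bonded to a ring oxygen (O2, O5), and both aryl groups stand on the outer, convex face, cis to H-6a and to the C3a oxygen. Each C–aryl bond is therefore the bond of a C-arylated cyclic acetal.
- Key disconnection: C1–aryl and C4–aryl, made last and together from a bis(lactol acetate) that already holds C3a and C6a, and two molecules of veratrole. No ring forms in this step.
- The bis-acetate comes from the 3a-silyloxy bis-lactone (i-Bu2AlH, then Ac2O), which comes from (R)-paraconic acid by α-methylenation, OsO4 dihydroxylation anti to the carboxyl group and lactonisation.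
- Ring order: the O5 ring is the lactone of paraconic acid and is present from the start; the O2 ring closes by lactonisation in step 5. Stereocentres: C6a by resolution, C3a in step 5, C1 and C4 in step 9.

Key step: step 9

Assumption: 1-phenylethylamine is used as the enantiomer for which the less soluble of the two diastereomeric salts of paraconic acid holds the (R)-acid.

Remarks:
- The carboxyl group is deliberately kept free up to step 5. As a carboxylate it keeps the proton on its α-carbon (the later C6a) non-acidic, so epimerisation, β-elimination of the lactone oxygen and migration of the exocyclic alkene into the ring are suppressed.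
- C1 and C4 of 9 and 10, and C4 of 12, are anomeric mixtures; their configuration is erased on ionisation.
- Partial loss of the silyl group in step 9 would give 14 directly and is harmless.

**Route**

Step 1
Reactants: 1 (±)-paraconic acid
Product: 2 1-phenylethylammonium (3R)-5-oxooxolane-3-carboxylate
Conditions: PhCH(Me)NH2 (1 equiv) of the handedness that crystallises with the (R)-acid, EtOH, reflux → 5 °C; recrystallise from EtOH
Reagents that add atoms: 1-phenylethylamine CC(N)c1ccccc1
Why: Classical resolution by diastereomeric salt crystallisation: the two salts differ in solubility, no bond at the stereocentre is touched, and the configuration of the later C6a is fixed here.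

Step 2
Reactants: 2 1-phenylethylammonium (3R)-5-oxooxolane-3-carboxylate
Product: 3 (R)-paraconic acid, (3R)-5-oxooxolane-3-carboxylic acid
Conditions: 2 M HCl (aq), 0 °C; continuous extraction with EtOAc
Reagents that add atoms: none
Why: Acid–base liberation: the mineral acid protonates the carboxylate and keeps the amine in water as its hydrochloride, under conditions that do not enolise the acid.

Step 3
Reactants: 3 (R)-paraconic acid
Product: 4 (4R)-2-oxooxolane-3,4-dicarboxylic acid (epimers at the new malonic carbon C3)
Conditions: MeOMgOCO2Me (2 M in DMF, excess), N2, 130 °C; then cold 6 M HCl, EtOAc; used crude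
Reagents that add atoms: methoxymagnesium methyl carbonate COC(=O)O[Mg]OC
Why: Stiles carboxylation, the standard entry to α-methylene paraconic acids: the substrate reacts as its magnesium carboxylate, so only the lactone α-CH2 is carboxylated (as a chelated magnesium enolate–carboxylate) and the carboxyl-bearing stereocentre is not deprotonated.

Step 4
Reactants: 4 (4R)-2-oxooxolane-3,4-dicarboxylic acid
Product: 5 (3R)-4-methylidene-5-oxooxolane-3-carboxylic acid
Conditions: 37% aq. HCHO, PhNHMe, NaOAc, AcOH, rt
Reagents that add atoms: formaldehyde C=O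
Why: Decarboxylative Mannich methylenation: the malonic half-acid is aminomethylated and the Mannich base fragments with loss of CO2 and amine to the exocyclic alkene, while the acetate buffer keeps 5 as acid or carboxylate so that C3 and the alkene position should hold.

Step 5
Reactants: 5 (3R)-4-methylidene-5-oxooxolane-3-carboxylic acid
Product: 7 (3aS,6aS)-3a-hydroxytetrahydro-1H,3H-furo[3,4-c]furan-1,4-dione, via diol acid 6 (not isolated)
Conditions: OsO4 (cat.), NMO, citric acid, t-BuOH/H2O, rt; then 1 M HCl, concentrate; TsOH·H2O (cat.), EtOAc, 60 °C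
Reagents that add atoms: osmium tetroxide O=[Os](=O)(=O)=O; N-methylmorpholine N-oxide C[N+]1([O-])CCOCC1; water O
Why: Catalytic OsO4 syn-dihydroxylation (acidic citric acid variant for electron-poor alkenes) should add to the alkene face anti to the neighbouring carboxyl group, which sets C3a with the tertiary hydroxyl trans and the new CH2OH cis to the carboxyl, and only this cis hydroxy acid can close the second γ-lactone on acid treatment (Fischer lactonisation), so a minor syn adduct would stay behind as an acid.

Step 6
Reactants: 7 (3aS,6aS)-3a-hydroxytetrahydro-1H,3H-furo[3,4-c]furan-1,4-dione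
Product: 8 (3aS,6aS)-3a-(triethylsilyloxy)tetrahydro-1H,3H-furo[3,4-c]furan-1,4-dione
Conditions: Et3SiOTf, 2,6-lutidine, CH2Cl2, −78 → 0 °C
Reagents that add atoms: triethylsilyl trifluoromethanesulfonate CC[Si](CC)(CC)OS(=O)(=O)C(F)(F)F
Why: Silyl triflate silylation reaches the hindered tertiary α-hydroxy lactone, and the weak, hindered base should not trigger β-elimination of the C3a oxygen from the C6a enolate.

Step 7
Reactants: 8 (3aS,6aS)-3a-(triethylsilyloxy)tetrahydro-1H,3H-furo[3,4-c]furan-1,4-dione
Product: 9 (3aS,6aS)-3a-(triethylsilyloxy)tetrahydro-1H,3H-furo[3,4-c]furan-1,4-diol (anomers at C1 and C4)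
Conditions: i-Bu2AlH (2.4 equiv), CH2Cl2, −78 °C; MeOH, aq. KNaC4H4O6
Reagents that add atoms: none
Why: Half-reduction of lactones to lactols with i-Bu2AlH: each lactone is held as a tetrahedral aluminium hemiacetal at −78 °C and released as the lactol on work-up, with C3a and C6a untouched.

Step 8
Reactants: 9 (3aS,6aS)-3a-(triethylsilyloxy)tetrahydro-1H,3H-furo[3,4-c]furan-1,4-diol
Product: 10 (3aS,6aS)-3a-(triethylsilyloxy)tetrahydro-1H,3H-furo[3,4-c]furan-1,4-diyl diacetate (anomers at C1 and C4)
Conditions: Ac2O, pyridine, DMAP (cat.), CH2Cl2, 0 °C → rt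
Reagents that add atoms: acetic anhydride CC(=O)OC(C)=O
Why: DMAP-catalysed acetylation of the two hemiacetal hydroxyls gives the ionisable anomeric acetates, the tertiary oxygen being already blocked as a non-participating silyl ether.

Step 9
Reactants: 10 (3aS,6aS)-3a-(triethylsilyloxy)tetrahydro-1H,3H-furo[3,4-c]furan-1,4-diyl diacetate; 11 veratrole (excess, two equivalents consumed)
Product: 13 O-triethylsilyl isogmelinol (1S,3aS,4R,6aR), via C1-monoaryl C4-acetate 12 (not isolated)
Conditions: Me3SiOTf (2.4 equiv), veratrole (5 equiv), CH2Cl2, −78 → −20 °C; Et3N, aq. NaHCO3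
Reagents that add atoms: none
Why: Me3SiOTf ionises each anomeric acetate to a ring oxocarbenium ion (C1=O2 first, then the inductively deactivated C4=O5), veratrole attacks it at the position para to one methoxy group and the arenium ion loses a proton, a Friedel–Crafts alkylation whose closest precedents are the Lewis acid C-arylation of furanosyl acetates with methoxybenzenes (aryl C-glycosides) and the acid-mediated C-arylation of furofuran lactols in the lignan series. No ring is closed; the two C–aryl bonds and the stereocentres C1 and C4 are formed. C1 is set by attack on the convex face of the cis-fused bicycle, anti to the O5 ring, which places the aryl cis to H-6a. C4 is set by attack on the same convex face, cis to the C3a oxygen, as expected from the fold of the bicycle and from the 1,2-cis preference of five-membered oxocarbenium ions that carry an alkoxy group on the neighbouring carbon; the silyl ether cannot bridge to C4 as an ester would. Para regioselectivity on veratrole follows from the methoxy directing effect and the bulk of the electrophile, and the triflic acid set free keeps the benzylic C–O bonds ionising reversibly, so that a kinetically formed endo aryl can still move to the exo position.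

Step 10
Reactants: 13 O-triethylsilyl isogmelinol
Product: 14 isogmelinol, (1S,3aS,4R,6aR)-1,4-bis(3,4-dimethoxyphenyl)tetrahydro-1H,3H-furo[3,4-c]furan-3a-ol
Conditions: HF·pyridine, pyridine, THF, 0 °C → rt
Reagents that add atoms: none
Why: Fluoride-driven desilylation (strong Si–F bond) frees the tertiary alcohol, and the pyridine buffer should keep the two benzylic acetal-type carbons from ionising, so C1 and C4 are not scrambled.

**Compound list**

1 | (±)-paraconic acid, rac-5-oxooxolane-3-carboxylic acid | O=C1CC(C(=O)O)CO1 | starting material
2 | 1-phenylethylammonium (3R)-5-oxooxolane-3-carboxylate (one diastereomer; amine stereochemistry not shown here or in step 1) | CC([NH3+])c1ccccc1.O=C1C[C@@H](C(=O)[O-])CO1 | intermediate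
3 | (R)-paraconic acid, (3R)-5-oxooxolane-3-carboxylic acid | O=C1C[C@@H](C(=O)O)CO1 | intermediate
4 | (4R)-2-oxooxolane-3,4-dicarboxylic acid (C3 epimers) | O=C1C(C(=O)O)[C@@H](C(=O)O)CO1 | intermediate
5 | (3R)-4-methylidene-5-oxooxolane-3-carboxylic acid | C=C1C(=O)OC[C@@H]1C(=O)O | intermediate
6 | (3S,4S)-4-hydroxy-4-(hydroxymethyl)-5-oxooxolane-3-carboxylic acid (diol acid) | OC[C@]1(O)C(=O)OC[C@@H]1C(=O)O | intermediate (not isolated)
7 | (3aS,6aS)-3a-hydroxytetrahydro-1H,3H-furo[3,4-c]furan-1,4-dione | O=C1OC[C@]2(O)C(=O)OC[C@H]12 | intermediate
8 | (3aS,6aS)-3a-(triethylsilyloxy)tetrahydro-1H,3H-furo[3,4-c]furan-1,4-dione | O=C1OC[C@]2(O[Si](CC)(CC)CC)C(=O)OC[C@H]12 | intermediate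
9 | (3aS,6aS)-3a-(triethylsilyloxy)tetrahydro-1H,3H-furo[3,4-c]furan-1,4-diol (anomers) | OC1OC[C@]2(O[Si](CC)(CC)CC)C(O)OC[C@H]12 | intermediate
10 | (3aS,6aS)-3a-(triethylsilyloxy)tetrahydro-1H,3H-furo[3,4-c]furan-1,4-diyl diacetate (anomers) | CC(=O)OC1OC[C@]2(O[Si](CC)(CC)CC)C(OC(C)=O)OC[C@H]12 | intermediate
11 | veratrole, 1,2-dimethoxybenzene | COc1ccccc1OC | starting material
12 | (1S,3aS,6aR)-1-(3,4-dimethoxyphenyl)-3a-(triethylsilyloxy)tetrahydro-1H,3H-furo[3,4-c]furan-4-yl acetate (C4 anomers) | COc1ccc([C@H]2OC[C@]3(O[Si](CC)(CC)CC)C(OC(C)=O)OC[C@H]23)cc1OC | intermediate (not isolated)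
13 | O-triethylsilyl isogmelinol, (1S,3aS,4R,6aR)-1,4-bis(3,4-dimethoxyphenyl)-3a-(triethylsilyloxy)tetrahydro-1H,3H-furo[3,4-c]furan | COc1ccc([C@H]2OC[C@]3(O[Si](CC)(CC)CC)[C@@H](c4ccc(OC)c(OC)c4)OC[C@H]23)cc1OC | intermediate
14 | isogmelinol, (1S,3aS,4R,6aR)-1,4-bis(3,4-dimethoxyphenyl)tetrahydro-1H,3H-furo[3,4-c]furan-3a-ol | COc1ccc([C@H]2OC[C@]3(O)[C@@H](c4ccc(OC)c(OC)c4)OC[C@H]23)cc1OC | target

**Step count**

Total: 10 steps. Longest linear sequence: 10 steps (1 → 14); veratrole 11 enters in step 9.

**Steps most likely to fail**

Step 9. The process at risk is attack of veratrole on the C4 oxocarbenium ion from the concave face, because the convex face there carries the triethylsilyloxy group, which would leave the C4 aryl endo. The fallback sets out from 10 and comes back at 14, and replaces kinetic by thermodynamic control at C4. The arylation is run as in step 9 and its outcome at C4 is accepted, the product then being the C4-endo epimer of 13, (1S,3aS,4S,6aR)-1,4-bis(3,4-dimethoxyphenyl)-3a-(triethylsilyloxy)tetrahydro-1H,3H-furo[3,4-c]furan F1. HF·pyridine should free the tertiary alcohol to give 4-epi-isogmelinol F2. F2 is then equilibrated with a Brønsted acid (TsOH·H2O, CH2Cl2, rt): the benzylic C4–O5 bond opens to a para-methoxy-stabilised benzylic cation and recloses, the epimerisation by which the diastereomers of furofuran lignans interconvert. Without the silyl group the exo aryl, cis to the small hydroxyl, should be the favoured position. Isogmelinol 14 is separated by chromatography and the remaining F2 is resubmitted.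

Step 3. The process at risk is loss of configuration at the carboxyl-bearing carbon, or opening of the lactone, during the hot basic carboxylation. The fallback sets out from 3 and comes back at 5, and replaces the thermodynamic carboxylation by kinetic enolate chemistry at low temperature. (R)-Paraconic acid 3 is converted into its dianion (LiN(SiMe3)2, 2.2 equiv, THF, −78 °C: carboxylate first, then the lactone enolate at C4). Me2N=CH2+ I− should give the Mannich base (3R)-4-[(dimethylamino)methyl]-5-oxooxolane-3-carboxylic acid F3. MeI in MeOH quaternises it to 1-[(4R)-4-carboxy-2-oxooxolan-3-yl]-N,N,N-trimethylmethanaminium iodide F4, and aq. NaHCO3 eliminates trimethylamine (Hofmann-type elimination) to give 5 after acidification. The stereocentre stays α to a carboxylate throughout and never meets base above 0 °C.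

Step 7. The process at risk is over-reduction when the aluminium hemiacetal collapses, and loss of the free bis-lactol through ring–chain equilibration with β-elimination of the silyloxy group. The fallback sets out from 8 and comes back at 10, replacing steps 7 and 8 by an in-situ reductive acetylation. After i-Bu2AlH (2.4 equiv, CH2Cl2, −78 °C), pyridine, DMAP and Ac2O are added at −78 °C and the mixture is warmed to 0 °C. The bis(diisobutylaluminium) hemiacetal (3aS,6aS)-1,4-bis[(diisobutylalumanyl)oxy]-3a-(triethylsilyloxy)tetrahydro-1H,3H-furo[3,4-c]furan F5 is thus acetylated directly to 10, and the free bis-lactol 9 is never formed.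

**Further compounds**

F1 | step 9 | (1S,3aS,4S,6aR)-1,4-bis(3,4-dimethoxyphenyl)-3a-(triethylsilyloxy)tetrahydro-1H,3H-furo[3,4-c]furan (C4-endo epimer of 13) | COc1ccc([C@H]2OC[C@]3(O[Si](CC)(CC)CC)[C@H](c4ccc(OC)c(OC)c4)OC[C@H]23)cc1OC
F2 | step 9 | (1S,3aS,4S,6aR)-1,4-bis(3,4-dimethoxyphenyl)tetrahydro-1H,3H-furo[3,4-c]furan-3a-ol (4-epi-isogmelinol) | COc1ccc([C@H]2OC[C@]3(O)[C@H](c4ccc(OC)c(OC)c4)OC[C@H]23)cc1OC
F3 | step 3 | (3R)-4-[(dimethylamino)methyl]-5-oxooxolane-3-carboxylic acid (C4 epimers) | CN(C)CC1C(=O)OC[C@@H]1C(=O)O
F4 | step 3 | 1-[(4R)-4-carboxy-2-oxooxolan-3-yl]-N,N,N-trimethylmethanaminium iodide | C[N+](C)(C)CC1C(=O)OC[C@@H]1C(=O)O.[I-]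
F5 | step 7 | (3aS,6aS)-1,4-bis[(diisobutylalumanyl)oxy]-3a-(triethylsilyloxy)tetrahydro-1H,3H-furo[3,4-c]furan | CC(C)C[Al](CC(C)C)OC1OC[C@]2(O[Si](CC)(CC)CC)C(O[Al](CC(C)C)CC(C)C)OC[C@H]12
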